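**Retrosynthetic overview**
1. The C3 silyl ether is removed last; the C6 chloride and the C5=C16 methylene come from an ene-type chlorination of a C5=C6 oxocene, and that ring (ring C) comes from ring-closing metathesis.
2. Ring B (pyran), the quaternary C8 and the C9 carbinol come from one SmI2 ketyl/β-alkoxyacrylate cyclisation; the spiro-lactone follows by lactonisation and C17 methylation; the acrylate comes from oxa-Michael addition of the C2 hydroxyl to an ynoate.
3. The C2/C3 anti-diol chain comes from a Weinreb ketone synthesis, enolate hydroxylation and chelation-controlled reduction; the C11/C12 cis-diol from face-selective dihydroxylation of a ring-A diene.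
4. Key step: Birch reductive methylation of m-toluic acid breaks the arene and creates quaternary C1 with a skipped diene; a formaldehyde ene reaction then installs C9 at C10 and moves the diene into conjugation.
5. Ring order: A (from the arene), then B with the lactone, then C.

Assumptions: positions carry briarane numbering (ring A = C1, C10–C14; C15 and C20 = methyls on C1 and C11; C16 on C5; C17–C19 = lactone carbons, C18 = methyl on C17); in step 2 the amine enantiomer is taken as the one whose salt with the (S)-acid is the less soluble.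

**Route**

Step 1
Reactants: 1 3-methylbenzoic acid (m-toluic acid)
Product: 3 rac-1,3-dimethylcyclohexa-2,5-diene-1-carboxylic acid, via dilithium dienediolate 2 (not isolated)
Conditions: Li, NH3(l), THF, −78 °C; then MeI, −78 °C → rt; aq. HCl
Reagents that add atoms: iodomethane, CI
Why: Birch reductive alkylation, in which dissolving-metal reduction gives the cross-conjugated dienediolate that is methylated at the carboxyl-bearing carbon, so aromaticity is broken, quaternary C1 (with C15) is created as a racemate, and a skipped diene carrying the future C20 methyl on one alkene is left.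

Step 2
Reactants: 3 rac-1,3-dimethylcyclohexa-2,5-diene-1-carboxylic acid
Product: 4 1-phenylethylammonium (S)-1,3-dimethylcyclohexa-2,5-diene-1-carboxylate
Conditions: 1-phenylethylamine (1.0 equiv) of the appropriate hand, EtOAc/EtOH, two crystallisations
Reagents that add atoms: 1-phenylethylamine, CC(N)c1ccccc1
Why: Classical resolution by crystallisation of diastereomeric ammonium carboxylate salts, which selects the 1S enantiomer from which every later substrate-controlled step is relayed.

Step 3
Reactants: 4 1-phenylethylammonium (S)-1,3-dimethylcyclohexa-2,5-diene-1-carboxylate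
Product: 7 (S)-N-methoxy-N,1,3-trimethylcyclohexa-2,5-diene-1-carboxamide, via free acid 5 (not isolated), via acid chloride 6 (not isolated)
Conditions: 1 M HCl/Et2O; (COCl)2, DMF (cat.), CH2Cl2, 0 °C → rt; MeNHOMe·HCl, pyridine, CH2Cl2, 0 °C
Reagents that add atoms: N,O-dimethylhydroxylamine hydrochloride, CNOC.Cl
Why: Acid liberation, acid chloride formation and amidation give the Weinreb amide without touching the quaternary stereocentre and provide a bulky, Lewis-basic C2 group for the next step.

Step 4
Reactants: 7 (S)-N-methoxy-N,1,3-trimethylcyclohexa-2,5-diene-1-carboxamide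
Product: 8 (1S,6S)-6-(hydroxymethyl)-N-methoxy-N,1,5-trimethylcyclohexa-2,4-diene-1-carboxamide
Conditions: (CH2O)n, Me2AlCl (3 equiv), CH2Cl2, −78 → 0 °C
Reagents that add atoms: paraformaldehyde (as formaldehyde), C=O
Why: Me2AlCl-promoted carbonyl-ene reaction of formaldehyde, which bonds to C10 (the less substituted end of the only trisubstituted alkene) on the face anti to the aluminium-complexed amide so that C9 ends cis to the C15 methyl (10S), while the doubly allylic C12–H is transferred and the alkenes become the conjugated C11=C12–C13=C14 diene.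

Step 5
Reactants: 8 (1S,6S)-6-(hydroxymethyl)-N-methoxy-N,1,5-trimethylcyclohexa-2,4-diene-1-carboxamide
Product: 9 C9 triethylsilyl ether of 8
Conditions: TESCl, imidazole, CH2Cl2, 0 °C
Reagents that add atoms: chlorotriethylsilane, CC[Si](Cl)(CC)CC
Why: Standard silylation of the primary C9 hydroxyl, which later allows a one-step unveiling of the C9 aldehyde.

Step 6
Reactants: 9 C9 triethylsilyl ether of 8
Product: 10 ring-A 11,12-cis-diol (1S,10S,11S,12R; C13=C14 retained; Weinreb amide on C1; CH2OTES on C10)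
Conditions: OsO4 (2 mol%), NMO, acetone–H2O (10:1), 0 °C
Reagents that add atoms: N-methylmorpholine N-oxide, C[N+]1([O-])CCOCC1; water, O
Why: Upjohn dihydroxylation, in which OsO4 adds to the more electron-rich trisubstituted C11=C12 alkene of the diene from the face anti to the adjacent C10 CH2OTES group, setting 11S and 12R as a cis-diol and leaving the hindered C13=C14 alkene.

Step 7
Reactants: 10 ring-A 11,12-cis-diol
Product: 11 11,12-O-isopropylidene acetal of 10
Conditions: 2-methoxypropene, PPTS (cat.), CH2Cl2, 0 °C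
Reagents that add atoms: 2-methoxypropene, COC(C)=C
Why: Acid-catalysed acetonide formation on the cis-1,2-diol under anhydrous conditions that the primary triethylsilyl ether survives.

Step 8
Reactants: 11 11,12-O-isopropylidene acetal of 10
Product: 12 C2 ketone bearing the C3–C5(C16) 3-methylbut-3-enyl chain
Conditions: CH2=C(Me)CH2CH2MgBr, THF, 0 °C → rt; aq. NH4Cl
Reagents that add atoms: 3-methylbut-3-en-1-ylmagnesium bromide, C=C(C)CC[Mg]Br
Why: Weinreb ketone synthesis, the chelated tetrahedral intermediate preventing over-addition and delivering C3, C4, C5 and C16 in one operation.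

Step 9
Reactants: 12 C2 ketone
Product: 13 (3R)-3-hydroxy C2 ketone
Conditions: KHMDS, THF, −78 °C; (camphorsulfonyl)oxaziridine; aq. NH4Cl
Reagents that add atoms: (camphorsulfonyl)oxaziridine, CC1(C)C2CCC13CS(=O)(=O)N4OC34C2
Why: Davis asymmetric enolate hydroxylation, in which the Z potassium enolate (C3 is the only enolisable position) is oxidised by the chiral N-sulfonyloxaziridine antipode that delivers oxygen to the face giving 3R.

Step 10
Reactants: 13 (3R)-3-hydroxy C2 ketone
Product: 14 (2S,3R)-2,3-anti-diol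
Conditions: Zn(BH4)2, Et2O, −30 °C
Reagents that add atoms: none
Why: Chelation-controlled (Cram-chelate) ketone reduction, zinc bridging the C2 carbonyl and the C3 hydroxyl so that hydride adds anti to the C4 chain and gives the 2S carbinol anti to C3–OH.

Step 11
Reactants: 14 (2S,3R)-2,3-anti-diol
Product: 15 3-O-tert-butyldimethylsilyl ether of 14 (C2–OH free)
Conditions: TBSCl, imidazole, DMF, 0 °C → rt
Reagents that add atoms: tert-butyldimethylsilyl chloride, CC(C)(C)[Si](C)(C)Cl
Why: Selective silylation of the C3 hydroxyl, the C2 hydroxyl being neopentyl (next to quaternary C1) and therefore much slower.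

Step 12
Reactants: 16 methyl propiolate, 17 (E)-but-2-enal (crotonaldehyde)
Product: 18 methyl (S,E)-4-hydroxyhept-5-en-2-ynoate
Conditions: Me2Zn, ProPhenol ligand (10 mol%, antipode giving 4S), Ph3P=O (20 mol%), toluene, 0 °C
Reagents that add atoms: none
Why: Zinc–ProPhenol catalysed asymmetric alkynylation of an enal (Trost), the dinuclear zinc alkynylide adding to one aldehyde face to set the carbinol that becomes C7.

Step 13
Reactants: 18 methyl (S,E)-4-hydroxyhept-5-en-2-ynoate
Product: 19 methyl (S,E)-4-(triethylsilyloxy)hept-5-en-2-ynoate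
Conditions: TESCl, imidazole, CH2Cl2, 0 °C
Reagents that add atoms: chlorotriethylsilane, CC[Si](Cl)(CC)CC
Why: Standard silylation, which blocks tetronate formation until after ring B is closed.

Step 14
Reactants: 15 3-O-tert-butyldimethylsilyl ether of 14, 19 methyl (S,E)-4-(triethylsilyloxy)hept-5-en-2-ynoate
Product: 20 (E)-β-alkoxyacrylate linking C2–O–C8 (C8=C17H–C19O2Me; C7 OTES; propenyl on C7)
Conditions: PMe3 (20 mol%), CH2Cl2, 0 °C → rt
Reagents that add atoms: none
Why: Phosphine-catalysed oxa-Michael addition of the only free hydroxyl to the ynoate, giving the thermodynamically favoured E β-alkoxyacrylate without affecting C2 or C7.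

Step 15
Reactants: 20 (E)-β-alkoxyacrylate
Product: 21 C9 aldehyde of 20
Conditions: (COCl)2, DMSO, CH2Cl2, −78 → −30 °C; Et3N
Reagents that add atoms: none
Why: Swern oxidation run directly on the primary triethylsilyl ether (silyl transfer to the chlorosulfonium, then ylide fragmentation), the secondary silyl ethers being inert, so the aldehyde appears only once the C2 oxygen is masked.

Step 16
Reactants: 21 C9 aldehyde of 20
Product: 23 ring-B spiro-lactone (8S,9R; C9–OH; lactone C19–O–C7; C17 H2), via hydroxy ester 22 (not isolated)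
Conditions: SmI2 (3 equiv), MeOH (3 equiv), THF, −78 → 0 °C; then HF·pyridine, pyridine, THF, 0 °C → rt
Reagents that add atoms: none
Why: SmI2 ketyl–olefin reductive cyclisation onto the β-alkoxyacrylate (Nakata-type pyran synthesis) through a chair transition state with samarium bridging ketyl and ester, which puts C17 and C3 equatorial, C7 axial and C9–OH equatorial (8S, 9R) on a ring forced trans by C1/C10, followed by selective triethylsilyl removal and lactonisation of the C7 hydroxyl onto C19.

Step 17
Reactants: 23 ring-B spiro-lactone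
Product: 25 (17R)-17-methyl spiro-lactone, via C17-epimeric methyl lactone 24 (not isolated)
Conditions: LDA (2.2 equiv), THF–DMPU, −78 °C; MeI (1.0 equiv); then LDA (1.5 equiv), −78 °C; AcOH, −78 °C
Reagents that add atoms: iodomethane, CI
Why: Lactone enolate alkylation followed by re-enolisation and kinetic protonation at −78 °C (to suppress β-alkoxide elimination), both electrophiles approaching C17 from the lactone face that carries only the ring oxygen and H7, so methylation gives the 17-epimer and the final protonation gives 17R with the methyl cis to C9.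

Step 18
Reactants: 25 (17R)-17-methyl spiro-lactone
Product: 26 9,11,12-triol (3-O-TBS retained)
Conditions: BiCl3 (10 mol%), MeCN–H2O (50:1), rt
Reagents that add atoms: none
Why: Mild Lewis-acid acetonide hydrolysis that leaves the secondary silyl ether, the lactone and both side-chain alkenes intact.

Step 19
Reactants: 26 9,11,12-triol
Product: 27 9,11,12-triacetate (metathesis precursor)
Conditions: Ac2O, DMAP, Et3N, CH2Cl2, rt → 40 °C
Reagents that add atoms: acetic anhydride, CC(=O)OC(C)=O
Why: DMAP-catalysed acetylation of the secondary C9 and C12 hydroxyls and, on warming, of the tertiary C11 hydroxyl, with C3 protected as its silyl ether.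

Step 20
Reactants: 27 9,11,12-triacetate
Product: 28 5Z-oxocene (ring C closed, C5 methyl, C5=C6)
Conditions: second-generation Hoveyda–Grubbs catalyst RuCl2(SIMes)(=CH–C6H4-2-OiPr) (15 mol%), toluene (2 mM), 80 °C
Reagents that add atoms: none
Why: Ring-closing metathesis between the propenyl group on C7 and the 1,1-disubstituted alkene on C4, releasing propene and giving the Z trisubstituted alkene of the eight-membered cyclic ether.

Step 21
Reactants: 28 5Z-oxocene
Product: 29 3-O-tert-butyldimethylsilyl ether of the target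
Conditions: NCS (1.1 equiv), PhSeCl (10 mol%), CH2Cl2, 0 °C → rt
Reagents that add atoms: N-chlorosuccinimide, O=C1CCC(=O)N1Cl
Why: Selenium-catalysed ene-type allylic chlorination (Hori–Sharpless), in which the electrophile engages the only trisubstituted electron-rich alkene from its exposed convex face, chlorine ends on C6 (6S) and the C16 methyl loses a proton to give the exocyclic methylene.

Step 22
Reactants: 29 3-O-tert-butyldimethylsilyl ether of the target
Product: 30 target CNP0333938.3
Conditions: HF·pyridine, pyridine, THF, 0 °C → rt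
Reagents that add atoms: none
Why: Fluoride-mediated desilylation under buffered conditions that the acetates, the lactone and the allylic chloride tolerate.

**Compound list**
1 | 3-methylbenzoic acid | Cc1cccc(C(=O)O)c1 | starting material
2 | dilithium (3-methylcyclohexa-2,5-dien-1-ylidene)methanediolate | CC1=CC(=C([O-])[O-])C=CC1.[Li+].[Li+] | intermediate
3 | rac-1,3-dimethylcyclohexa-2,5-diene-1-carboxylic acid | CC1(C(=O)O)C=CCC(C)=C1 | intermediate
4 | 1-phenylethylammonium (S)-1,3-dimethylcyclohexa-2,5-diene-1-carboxylate (amine drawn without its configuration, here and in step 2) | C[C@]1(C(=O)[O-])C=CCC(C)=C1.CC([NH3+])c1ccccc1 | intermediate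
5 | (S)-1,3-dimethylcyclohexa-2,5-diene-1-carboxylic acid | C[C@]1(C(=O)O)C=CCC(C)=C1 | intermediate
6 | (S)-1,3-dimethylcyclohexa-2,5-diene-1-carbonyl chloride | C[C@]1(C(=O)Cl)C=CCC(C)=C1 | intermediate
7 | (S)-N-methoxy-N,1,3-trimethylcyclohexa-2,5-diene-1-carboxamide | C[C@]1(C(=O)N(C)OC)C=CCC(C)=C1 | intermediate
8 | (1S,6S)-6-(hydroxymethyl)-N-methoxy-N,1,5-trimethylcyclohexa-2,4-diene-1-carboxamide | C[C@]1(C(=O)N(C)OC)C=CC=C(C)[C@@H]1CO | intermediate
9 | C9 triethylsilyl ether of 8 | C[C@]1(C(=O)N(C)OC)C=CC=C(C)[C@@H]1CO[Si](CC)(CC)CC | intermediate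
10 | ring-A 11,12-cis-diol (1S,10S,11S,12R) | C[C@]1(C(=O)N(C)OC)C=C[C@@H](O)[C@@](C)(O)[C@@H]1CO[Si](CC)(CC)CC | intermediate
11 | 11,12-O-isopropylidene acetal of 10 | C[C@]1(C(=O)N(C)OC)C=C[C@H]2OC(C)(C)O[C@@]2(C)[C@@H]1CO[Si](CC)(CC)CC | intermediate
12 | C2 ketone with 3-methylbut-3-enyl chain | C[C@]1(C(=O)CCC(C)=C)C=C[C@H]2OC(C)(C)O[C@@]2(C)[C@@H]1CO[Si](CC)(CC)CC | intermediate
13 | (3R)-3-hydroxy C2 ketone | C[C@]1(C(=O)[C@H](O)CC(C)=C)C=C[C@H]2OC(C)(C)O[C@@]2(C)[C@@H]1CO[Si](CC)(CC)CC | intermediate
14 | (2S,3R)-2,3-anti-diol | C[C@]1([C@H](O)[C@H](O)CC(C)=C)C=C[C@H]2OC(C)(C)O[C@@]2(C)[C@@H]1CO[Si](CC)(CC)CC | intermediate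
15 | 3-O-TBS ether of 14 | C[C@]1([C@H](O)[C@H](O[Si](C)(C)C(C)(C)C)CC(C)=C)C=C[C@H]2OC(C)(C)O[C@@]2(C)[C@@H]1CO[Si](CC)(CC)CC | intermediate
16 | methyl propiolate | C#CC(=O)OC | starting material
17 | (E)-but-2-enal | C/C=C/C=O | starting material
18 | methyl (S,E)-4-hydroxyhept-5-en-2-ynoate | COC(=O)C#C[C@@H](O)/C=C/C | intermediate
19 | methyl (S,E)-4-(triethylsilyloxy)hept-5-en-2-ynoate | COC(=O)C#C[C@@H](O[Si](CC)(CC)CC)/C=C/C | intermediate
20 | (E)-β-alkoxyacrylate from 15 and 19 | C[C@]1([C@H](O/C(=C/C(=O)OC)[C@@H](O[Si](CC)(CC)CC)/C=C/C)[C@H](O[Si](C)(C)C(C)(C)C)CC(C)=C)C=C[C@H]2OC(C)(C)O[C@@]2(C)[C@@H]1CO[Si](CC)(CC)CC | intermediate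
21 | C9 aldehyde of 20 | C[C@]1([C@H](O/C(=C/C(=O)OC)[C@@H](O[Si](CC)(CC)CC)/C=C/C)[C@H](O[Si](C)(C)C(C)(C)C)CC(C)=C)C=C[C@H]2OC(C)(C)O[C@@]2(C)[C@@H]1C=O | intermediate
22 | ring-B hydroxy ester (C9–OH, CH2CO2Me and CH(OTES)-propenyl on C8) | CC(=C)C[C@@H](O[Si](C)(C)C(C)(C)C)[C@H]2O[C@]([C@H](O)[C@@H]4[C@]2(C)C=C[C@H]5OC(C)(C)O[C@]54C)(CC(=O)OC)[C@@H](O[Si](CC)(CC)CC)/C=C/C | intermediate
23 | ring-B spiro-lactone, C17 unsubstituted | CC(=C)C[C@@H](O[Si](C)(C)C(C)(C)C)[C@H]2O[C@]3([C@H](O)[C@@H]4[C@]2(C)C=C[C@H]5OC(C)(C)O[C@]54C)CC(=O)O[C@H]3/C=C/C | intermediate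
24 | C17-epimeric 17-methyl spiro-lactone | CC(=C)C[C@@H](O[Si](C)(C)C(C)(C)C)[C@H]2O[C@]3([C@H](O)[C@@H]4[C@]2(C)C=C[C@H]5OC(C)(C)O[C@]54C)[C@H](C)C(=O)O[C@H]3/C=C/C | intermediate
25 | (17R)-17-methyl spiro-lactone | CC(=C)C[C@@H](O[Si](C)(C)C(C)(C)C)[C@H]2O[C@]3([C@H](O)[C@@H]4[C@]2(C)C=C[C@H]5OC(C)(C)O[C@]54C)[C@@H](C)C(=O)O[C@H]3/C=C/C | intermediate
26 | 9,11,12-triol | CC(=C)C[C@@H](O[Si](C)(C)C(C)(C)C)[C@H]2O[C@]3([C@H](O)[C@@H]4[C@]2(C)C=C[C@@H](O)[C@@]4(C)O)[C@@H](C)C(=O)O[C@H]3/C=C/C | intermediate
27 | 9,11,12-triacetate | CC(=C)C[C@@H](O[Si](C)(C)C(C)(C)C)[C@H]2O[C@]3([C@H](OC(C)=O)[C@@H]4[C@]2(C)C=C[C@@H](OC(C)=O)[C@@]4(C)OC(C)=O)[C@@H](C)C(=O)O[C@H]3/C=C/C | intermediate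
28 | 5Z-oxocene (ring C closed) | C1[C@@H](O[Si](C)(C)C(C)(C)C)[C@H]2O[C@]3([C@H](OC(C)=O)[C@@H]4[C@]2(C)C=C[C@@H](OC(C)=O)[C@@]4(C)OC(C)=O)[C@@H](C)C(=O)O[C@H]3/C=C1/C | intermediate
29 | 3-O-TBS ether of the target | C=C1C[C@@H](O[Si](C)(C)C(C)(C)C)[C@H]2O[C@]3([C@H](OC(C)=O)[C@@H]4[C@]2(C)C=C[C@@H](OC(C)=O)[C@@]4(C)OC(C)=O)[C@@H](C)C(=O)O[C@H]3[C@H]1Cl | intermediate
30 | CNP0333938.3 (1S,2S,3R,6S,7R,8S,9R,10S,11S,12R,17R) | C=C1C[C@@H](O)[C@H]2O[C@]3([C@H](OC(C)=O)[C@@H]4[C@]2(C)C=C[C@@H](OC(C)=O)[C@@]4(C)OC(C)=O)[C@@H](C)C(=O)O[C@H]3[C@H]1Cl | target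

**Step count and risk**
Total: 22 steps. Longest linear sequence: 20 steps (steps 1–11 and 14–22); steps 12–13 make the ynoate.

The three steps most likely to fail:

Step 21 (ene chlorination; exo versus endo alkene and the C6 configuration are not secured by precedent in this ring). The fallback sets out from 28 and returns at 29. The C5=C6 alkene of 28 is epoxidised with dimethyldioxirane (acetone, −20 °C) to the 5,6-epoxide F1. Cp2TiCl (from Cp2TiCl2 and Mn, THF) opens it by the trivalent titanium radical pathway to the C5 radical, and β-hydride loss from C16 gives the 6-hydroxy-5(16)-ene allylic alcohol F2. Displacement with inversion (PPh3, CCl4, or MsCl then LiCl) gives 29. Because epoxidation and direct chlorination use the same alkene face while the displacement inverts, this sequence delivers the C6 epimer that step 21 does not.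

Step 20 (metathesis to a trisubstituted alkene in a bridged eight-membered ring).

Step 16 (radical addition to a fully substituted acrylate carbon to form quaternary C8).

**Further compounds**
F1 | step 21 | 5,6-epoxide of 28 | C[C@@]15C[C@@H](O[Si](C)(C)C(C)(C)C)[C@H]2O[C@]3([C@H](OC(C)=O)[C@@H]4[C@]2(C)C=C[C@@H](OC(C)=O)[C@@]4(C)OC(C)=O)[C@@H](C)C(=O)O[C@H]3[C@@H]1O5
F2 | step 21 | 6-epi-hydroxy-5(16)-ene allylic alcohol | C=C1C[C@@H](O[Si](C)(C)C(C)(C)C)[C@H]2O[C@]3([C@H](OC(C)=O)[C@@H]4[C@]2(C)C=C[C@@H](OC(C)=O)[C@@]4(C)OC(C)=O)[C@@H](C)C(=O)O[C@H]3[C@@H]1O
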